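Assumption on the chemistry: compounds 1, 6 and 9 and all reagents and ligands are taken as commercial. The (S)-ligand in step 5 is expected to give the 2S product by analogy with additions to cyclic enones; if the first run shows the opposite sense, the (R)-ligand is used with no other change.

Numbering used throughout: 1 2',6'-dihydroxy-4'-methoxyacetophenone; 2 enaminone (not isolated); 3 5-hydroxy-7-methoxychromone; 4 its 6-iodide; 5 the 5-O-MOM ether of 4; 6 geranyl bromide; 7 arylzinc iodide (not isolated); 8 6-geranyl-7-methoxy-5-(methoxymethoxy)chromone; 9 3,4-dimethoxyphenylboronic acid; 10 (2S)-flavanone MOM ether; 11 target.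

## Analysis of the target

The target is a (2S)-flavanone: a benzene ring A (C4a, C5–C8, C8a) fused to a dihydropyranone (O1, C2, C3, C4=O), with a 3,4-dimethoxyphenyl ring B on C2. Ring A is fully differentiated: 5-OH (hydrogen-bonded to C4=O), an (E)-geranyl chain on C6, OMe on C7, and only C8 bearing hydrogen. C2 is the only stereocentre. It is benzylic to an electron-rich arene, bonded to O1, and β to the C4 ketone. Deprotonation at C3 therefore expels O1 (retro-oxa-Michael, E1cB) and gives an achiral 2'-hydroxychalcone, so any basic step after C2 is set threatens it. The geranyl chain has two trisubstituted alkenes; the C2''=C3'' alkene sits ortho to the 5-OH and can add that phenol under acid to give a chroman, and its E geometry must be carried through. C6 and C8 are both flanked by two oxygens and are electronically alike. In any open-chain precursor the two phenols ortho to the ketone compete for ring closure, which turns one C-geranyl ketone into both the 6- and the 8-geranyl flavanone. The difficulty is therefore not size but three coupled selectivity problems: the configuration of a labile C2, geranyl on C6 and not C8, and three distinct roles for the phloroglucinol oxygens (O1 in the ring, 5-OH free, 7-OMe).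

## Retrosynthetic reasoning

11 ⇒ 10. The last operation only unmasks the 5-OH. An acid-labile acetal is chosen because C2 is stable to mild acid but not to base, and because an acetal peri to C4=O leaves very easily.

10 ⇒ 8 + 9 (key disconnection, bond C2–C1'). The cut is made between C2 and ring B, not at O1–C2. The precursor 8 is a flat, achiral chromone in which O1–C2 already exists, so the stereocentre is created by C–C bond formation and never by the reversible oxa-Michael closure that also destroys it. The forward reaction must add the aryl group of 9 to the Re face of C2 (priorities O1 > C3 > H), 1,4 and not 1,2, leave the geranyl alkenes alone, and stop at the ketone. This step also joins the two halves of the molecule at the end, so all earlier chemistry is done on achiral material.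

8 ⇒ 5 + 6 (bond C6–C1''). The geranyl chain is attached as an intact C10 unit by coupling an aryl nucleophile at C6 (arylzinc 7, made from iodide 5) with the allylic bromide 6. The forward reaction has to give the linear product with the E alkene retained.

5 ⇒ 4 ⇒ 3 (bonds C6–I and O5–CH2). The distinction between C6 and C8 is made here. In 3 the only free phenol is the 5-OH, and C6 is its only open ortho position; C8 is para to it. The iodide is therefore placed by phenol-directed electrophilic substitution, and only then is the phenol capped. The cap is needed twice: the arylzinc 7 cannot coexist with an acidic OH, and a free 5-O/C4=O pair would bind rhodium as a β-ketoenolate chelate in the key step.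

3 ⇒ 1 (bonds O1–C2 and C2–C3). The pyranone is closed on acetophenone 1 by adding one carbon at the formate oxidation level. The two phenols of 1 are equivalent by symmetry, so only one chromone can form; the unused phenol becomes the 5-OH and the 4-OMe becomes 7-OMe. The regiochemical question that plagues the chalcone route does not arise.

## Alternatives that were turned down

Alternative 1: the textbook disconnection at O1–C2. Aldol condensation of the C-geranylated acetophenone A1 with the B-ring aldehyde would give chalcone A2, and an intramolecular oxa-Michael addition would close the ring. It was turned down for three reasons. A2 has two non-equivalent phenols ortho to the ketone, so closure leads to both the 6- and the 8-geranyl flavanone unless one phenol is selectively protected, and the more hindered one would have to be the protected one. The closure is the microscopic reverse of the racemisation pathway, so base gives racemate. Small-molecule asymmetric versions work well only when C3 carries an activating ester, which costs two more steps and an acidic, hot decarboxylation that the geranyl group would not tolerate.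

Alternative 2: disconnection at C2–H. The flavone A3 would be reduced enantioselectively at C2=C3 by a chiral copper hydride or by asymmetric hydrogenation. It was turned down because A3 is a doubly deactivated acceptor (a vinylogous ester conjugated to an electron-rich aryl group), for which asymmetric 1,4-reduction has thin precedent. Hydrogenation catalysts would also attack the geranyl alkenes or reduce on to the flavan-4-ol. The flavone needs ring B from the start and an acidic cyclodehydration, so the route is longer and less convergent.

Alternative 3: disconnection at C6–C1'' as the last C–C bond. The enantiopure flavanone A4 would be iodinated to A5 and then geranylated. It was turned down because the labile C2 centre would be set first and then carried through halogenation, metalation and palladium chemistry. Each of these involves bases or Lewis-acidic metals next to an enolisable C3 and a β-aryloxy leaving group. The iodination would also have to choose C6 over C8 and over ring B on a more crowded substrate.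

Key step: step 5

## Route

Step 1
Reactants: 1 2',6'-dihydroxy-4'-methoxyacetophenone
Product: 3 5-hydroxy-7-methoxy-4H-chromen-4-one, via enaminone 2 (not isolated)
Conditions: Me2NCH(OMe)2 (1.5 equiv), toluene, 90 °C; then conc. HCl, CH2Cl2, 40 °C
Reagents that add atoms: N,N-dimethylformamide dimethyl acetal, COC(OC)N(C)C
Why: Formamide-acetal condensation at the acetyl CH3 gives the enaminone, and acid-promoted addition–elimination of a phenol with loss of dimethylamine closes the pyranone (standard enaminone chromone synthesis); the two phenols of 1 are equivalent, so a single chromone should form.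

Step 2
Reactants: 3 5-hydroxy-7-methoxy-4H-chromen-4-one
Product: 4 5-hydroxy-6-iodo-7-methoxy-4H-chromen-4-one
Conditions: BnMe3N·ICl2 (1.05 equiv), CaCO3, CH2Cl2/MeOH, rt
Reagents that add atoms: benzyltrimethylammonium dichloroiodate, C[N+](C)(C)Cc1ccccc1.Cl[I-]Cl
Why: Electrophilic aromatic iodination; on 5-hydroxy-7-alkoxybenzopyranones the free, chelated 5-OH directs dichloroiodate to its ortho position C6, while C8 (para) and the pyranone C3 should react more slowly; CaCO3 takes up the HCl.

Step 3
Reactants: 4 5-hydroxy-6-iodo-7-methoxy-4H-chromen-4-one
Product: 5 6-iodo-7-methoxy-5-(methoxymethoxy)-4H-chromen-4-one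
Conditions: NaH, MOMCl, DMF, 0 °C to rt
Reagents that add atoms: chloromethyl methyl ether, COCCl
Why: O-Alkylation of the sodium phenoxide (Williamson type); a strong, non-nucleophilic base is used because the phenol is chelated and flanked by iodine, and it leaves the pyranone intact.

Step 4
Reactants: 5 6-iodo-7-methoxy-5-(methoxymethoxy)-4H-chromen-4-one, 6 geranyl bromide
Product: 8 6-[(2E)-3,7-dimethylocta-2,6-dien-1-yl]-7-methoxy-5-(methoxymethoxy)-4H-chromen-4-one, via arylzinc iodide 7 (not isolated)
Conditions: Zn dust (activated with BrCH2CH2Br, TMSCl), LiCl, THF, 45 °C; solution decanted from excess Zn; then 6, Pd(PPh3)4 (4 mol%), THF, 0 °C to rt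
Reagents that add atoms: zinc, [Zn] (stays only in intermediate 7)
Why: LiCl-promoted insertion of zinc into the C–I bond, helped by the two ortho oxygens, gives an arylzinc that does not attack the chromone; Negishi coupling with the allylic bromide proceeds through an (η3-geranyl)(aryl)palladium species that eliminates at the primary terminus, a coupling type known to give the linear product with the E geometry kept.

Step 5
Reactants: 8 6-[(2E)-3,7-dimethylocta-2,6-dien-1-yl]-7-methoxy-5-(methoxymethoxy)-4H-chromen-4-one, 9 (3,4-dimethoxyphenyl)boronic acid
Product: 10 (2S)-2-(3,4-dimethoxyphenyl)-6-[(2E)-3,7-dimethylocta-2,6-dien-1-yl]-7-methoxy-5-(methoxymethoxy)-2,3-dihydro-4H-chromen-4-one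
Conditions: [RhCl(C2H4)2]2 (1.5 mol%), (S)-MeO-F12-BIPHEP (3.3 mol%), aq. KOH (10 mol%), 9 (2.5 equiv), CH2Cl2/H2O (10:1), 30 °C
Reagents that add atoms: none
Why: Transmetalation from boron to Rh–OH gives an aryl–Rh(I) species, the chromone binds through C2=C3, syn-carborhodation places the aryl group on C2 and rhodium on C3 as an oxa-π-allyl enolate, and water protonates the enolate and regenerates Rh–OH. The closest known reaction type is the Rh(I)-catalysed asymmetric 1,4-addition of arylboronic acids to chromones (Hayashi–Miyaura reaction), which is established for 5,7-dioxygenated chromones with electron-poor atropisomeric bisphosphines and with chiral dienes. No ring is closed: the dihydropyranone is already present and O1–C2 is never broken, which is the point of the disconnection. C2 is set by the ligand alone, which should expose the Re face of C2 (O1 > C3 > H) to the migrating aryl group and so give 2S. The step needs 1,4- over 1,2-addition and no second addition to the product ketone; the peri 5-OMOM group shields C4=O in both 8 and 10, and the mild biphasic conditions disfavour over-addition. The geranyl alkenes are unactivated and trisubstituted and should not insert into aryl–Rh. The medium is near neutral and there is no free phenoxide, so retro-oxa-Michael opening of 10 should not compete, and the MOM ether keeps the 5-O/C4=O pair from sequestering rhodium as a chelate.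

Step 6
Reactants: 10 (2S)-2-(3,4-dimethoxyphenyl)-6-[(2E)-3,7-dimethylocta-2,6-dien-1-yl]-7-methoxy-5-(methoxymethoxy)-2,3-dihydro-4H-chromen-4-one
Product: 11 (2S)-2-(3,4-dimethoxyphenyl)-6-[(2E)-3,7-dimethylocta-2,6-dien-1-yl]-5-hydroxy-7-methoxy-2,3-dihydro-4H-chromen-4-one
Conditions: aq. HCl (3 M, 3 equiv), MeOH/THF, rt
Reagents that add atoms: none
Why: Acid-catalysed acetal exchange to methanol; a MOM ether peri to C4=O is unusually labile, so conditions mild enough to spare the geranyl alkenes should suffice, and C2 is configurationally stable to dilute acid at room temperature.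

## Compound list

1 | 1-(2,6-dihydroxy-4-methoxyphenyl)ethan-1-one (2',6'-dihydroxy-4'-methoxyacetophenone) | CC(=O)c1c(O)cc(OC)cc1O | starting material
2 | (E)-3-(dimethylamino)-1-(2,6-dihydroxy-4-methoxyphenyl)prop-2-en-1-one | CN(C)/C=C/C(=O)c1c(O)cc(OC)cc1O | intermediate (not isolated)
3 | 5-hydroxy-7-methoxy-4H-chromen-4-one | COc1cc(O)c2c(c1)occc2=O | intermediate
4 | 5-hydroxy-6-iodo-7-methoxy-4H-chromen-4-one | COc1cc2occc(=O)c2c(O)c1I | intermediate
5 | 6-iodo-7-methoxy-5-(methoxymethoxy)-4H-chromen-4-one | COCOc1c(I)c(OC)cc2occc(=O)c12 | intermediate
6 | geranyl bromide, (2E)-1-bromo-3,7-dimethylocta-2,6-diene | BrC/C=C(\C)CCC=C(C)C | starting material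
7 | [7-methoxy-5-(methoxymethoxy)-4-oxo-4H-chromen-6-yl]zinc iodide | COCOc1c([Zn]I)c(OC)cc2occc(=O)c12 | intermediate (not isolated)
8 | 6-[(2E)-3,7-dimethylocta-2,6-dien-1-yl]-7-methoxy-5-(methoxymethoxy)-4H-chromen-4-one | COCOc1c(C/C=C(\C)CCC=C(C)C)c(OC)cc2occc(=O)c12 | intermediate
9 | (3,4-dimethoxyphenyl)boronic acid | COc1ccc(B(O)O)cc1OC | starting material
10 | (2S)-2-(3,4-dimethoxyphenyl)-6-[(2E)-3,7-dimethylocta-2,6-dien-1-yl]-7-methoxy-5-(methoxymethoxy)-2,3-dihydro-4H-chromen-4-one | COc1ccc([C@@H]2CC(=O)c3c(cc(OC)c(C/C=C(\C)CCC=C(C)C)c3OCOC)O2)cc1OC | intermediate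
11 | (2S)-2-(3,4-dimethoxyphenyl)-6-[(2E)-3,7-dimethylocta-2,6-dien-1-yl]-5-hydroxy-7-methoxy-2,3-dihydro-4H-chromen-4-one | COc1ccc([C@@H]2CC(=O)c3c(cc(OC)c(C/C=C(\C)CCC=C(C)C)c3O)O2)cc1OC | target

## Step count and risk

Total steps: 6. Longest linear sequence: 6 steps, from 1 to 11; compounds 6 and 9 enter as bought.

Step 5 (key step). The carborhodation of an electron-rich, 5,7-dioxygenated chromone may be slow, so that protodeboronation of the electron-rich boronic acid consumes the reagent first. The selectivity may also be eroded by a second aryl addition to the C4 ketone, or by reversible opening of the rhodium enolate at O1–C2. The fallback sets out from 8 and separates bond formation from stereocontrol. Addition of 9 with the far more active achiral catalyst [Rh(OH)(cod)]2 in dioxane/water should give the racemic MOM-protected flavanone F1. A kinetic resolution by asymmetric transfer hydrogenation with an (R,R)-TsDPEN rhodium or ruthenium catalyst in HCO2H/Et3N should then reduce the 2R ketone to the cis-(2R,4R)-flavan-4-ol F2 and leave the 2S ketone, which is 10. The catalyst sense is assigned by analogy with the reduction of chroman-4-ones. This resolution can return at most half of the material, and it tolerates the MOM ether and the geranyl alkenes.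

Step 2. Positional control may be lost: attack at C8 or at the pyranone C3, or double iodination. The fallback sets out from 3 and fixes C6 by a different principle. The sodium phenoxide of 3 (NaH, toluene) is alkylated with 6 as a contact ion pair, which delivers the electrophile only to the carbon ortho to the oxygen and should give 6-geranyl-5-hydroxy-7-methoxychromone F3 by direct SN2 displacement. O-Alkylation is the expected competitor. Protection of F3 with NaH/MOMCl then gives 8, and steps 2 to 4 are bypassed.

Step 4. Zinc insertion into an electron-rich iodide with two ortho substituents may be slow, and the arylzinc may be reduced to the arene by adventitious protons. The allylpalladium intermediate may undergo syn–anti isomerisation (loss of E geometry) or couple at its tertiary end. The fallback sets out from 5 and replaces the stoichiometric metal insertion by a catalytic C–B bond formation that gives an isolable nucleophile. Miyaura borylation (B2pin2, PdCl2(dppf), KOAc, dioxane, 85 °C) should give the pinacol boronate F4. Suzuki–Miyaura allylation of F4 with 6 (Pd(PPh3)4, CsF, THF, 50 °C, kept anhydrous to limit protodeboronation of the 2,6-dialkoxyarylboronate) should then give 8.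

Step 6. The freed 5-OH may add to the C2''=C3'' alkene under acid to form a chroman, or the diene may be hydrated or cyclised. The fallback sets out from 4 and avoids acid at the end by changing the protecting group to an ester. Acetylation (Ac2O, pyridine, DMAP) should give 5-acetoxy-6-iodo-7-methoxychromone F5. The conditions of step 4 should turn it into 5-acetoxy-6-geranyl-7-methoxychromone F6; an ortho acetoxy group assists zinc insertion. The conditions of step 5, run without added hydroxide, should give the (2S)-5-acetoxyflavanone F7. Near-neutral methanolysis (NH4OAc, aqueous MeOH, rt) should then release 11. The acetate also makes the chromone a better acceptor in the key step; its drawback is the risk of premature hydrolysis.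

## Further compounds

F1 | step 5 | rac-2-(3,4-dimethoxyphenyl)-6-[(2E)-3,7-dimethylocta-2,6-dien-1-yl]-7-methoxy-5-(methoxymethoxy)-2,3-dihydro-4H-chromen-4-one | COc1ccc(C2CC(=O)c3c(cc(OC)c(C/C=C(\C)CCC=C(C)C)c3OCOC)O2)cc1OC
F2 | step 5 | (2R,4R)-2-(3,4-dimethoxyphenyl)-6-[(2E)-3,7-dimethylocta-2,6-dien-1-yl]-7-methoxy-5-(methoxymethoxy)-3,4-dihydro-2H-chromen-4-ol | COc1ccc([C@H]2C[C@@H](O)c3c(cc(OC)c(C/C=C(\C)CCC=C(C)C)c3OCOC)O2)cc1OC
F3 | step 2 | 6-[(2E)-3,7-dimethylocta-2,6-dien-1-yl]-5-hydroxy-7-methoxy-4H-chromen-4-one | COc1cc2occc(=O)c2c(O)c1C/C=C(\C)CCC=C(C)C
F4 | step 4 | 7-methoxy-5-(methoxymethoxy)-6-(4,4,5,5-tetramethyl-1,3,2-dioxaborolan-2-yl)-4H-chromen-4-one | COCOc1c(B2OC(C)(C)C(C)(C)O2)c(OC)cc2occc(=O)c12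
F5 | step 6 | 6-iodo-7-methoxy-4-oxo-4H-chromen-5-yl acetate | CC(=O)Oc1c(I)c(OC)cc2occc(=O)c12
F6 | step 6 | 6-[(2E)-3,7-dimethylocta-2,6-dien-1-yl]-7-methoxy-4-oxo-4H-chromen-5-yl acetate | CC(=O)Oc1c(C/C=C(\C)CCC=C(C)C)c(OC)cc2occc(=O)c12
F7 | step 6 | (2S)-2-(3,4-dimethoxyphenyl)-6-[(2E)-3,7-dimethylocta-2,6-dien-1-yl]-7-methoxy-4-oxo-3,4-dihydro-2H-chromen-5-yl acetate | COc1ccc([C@@H]2CC(=O)c3c(cc(OC)c(C/C=C(\C)CCC=C(C)C)c3OC(C)=O)O2)cc1OC
A1 | alternative 1 | 1-{3-[(2E)-3,7-dimethylocta-2,6-dien-1-yl]-2,6-dihydroxy-4-methoxyphenyl}ethan-1-one | CC(=O)c1c(O)cc(OC)c(C/C=C(\C)CCC=C(C)C)c1O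
A2 | alternative 1 | (2E)-3-(3,4-dimethoxyphenyl)-1-{3-[(2E)-3,7-dimethylocta-2,6-dien-1-yl]-2,6-dihydroxy-4-methoxyphenyl}prop-2-en-1-one | COc1ccc(/C=C/C(=O)c2c(O)cc(OC)c(C/C=C(\C)CCC=C(C)C)c2O)cc1OC
A3 | alternative 2 | 2-(3,4-dimethoxyphenyl)-6-[(2E)-3,7-dimethylocta-2,6-dien-1-yl]-7-methoxy-5-(methoxymethoxy)-4H-chromen-4-one | COc1ccc(-c2cc(=O)c3c(OCOC)c(C/C=C(\C)CCC=C(C)C)c(OC)cc3o2)cc1OC
A4 | alternative 3 | (2S)-2-(3,4-dimethoxyphenyl)-5-hydroxy-7-methoxy-2,3-dihydro-4H-chromen-4-one | COc1ccc([C@@H]2CC(=O)c3c(cc(OC)cc3O)O2)cc1OC
A5 | alternative 3 | (2S)-2-(3,4-dimethoxyphenyl)-5-hydroxy-6-iodo-7-methoxy-2,3-dihydro-4H-chromen-4-one | COc1ccc([C@@H]2CC(=O)c3c(cc(OC)c(I)c3O)O2)cc1OC
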